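The earlier runs and the new flask are calculated with constants of no real substance, noise included.

At early times I read a single rate: in the theta and eta runs, whose charges differ 12.0 times over, target stood at 10% of the charge after 12.0 h in both, so I took 0.00833 /h of the charge as the starting rate and assumed that percentages carry across charges.

the same everywhere: gas phase 200 mM (held)

|  | substrate | remark | time |
|---|---|---|---|
| theta | 0.15 M | run made earlier |  |
| eta | 1.8 M | run made earlier |  |
| ochre | 0.30 M |  | 50 h |
| red | 0.60 M |  | 50 h |
| green | 1.2 M |  | 50 h |
| teal | 2.5 M |  | 50 h |

| run | time / h | target / % | substrate / % |
|---|---|---|---|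
| theta | 12.0 | 10 | 90 |
| theta | 25.0 | 17 | 80 |
| theta | 40.0 | 20 | 68 |
| theta | 48.0 | 22 | 64 |
| eta | 12.0 | 10 | 89 |
| eta | 25.0 | 15 | 80 |
| eta | 40.0 | 19 | 69 |
| eta | 48.0 | 24 | 65 |

(standard deviation of a reading: 1.5 percentage points)

- at the start none of the gas phase is in solution
- a reading or a percentage of target counts all its forms, free or not
- the concentration of target that is asked is that of its free form alone
- "hardly changes" means that all values lie within two and a half points (for a concentration: within two and a half percent of the largest)

* [target] (only what is free in solution, in the first phase) at the end for ochre, red, green, teal, in this order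
* how the row runs (rises all the way / rises, then falls / falls, then rises / hardly changes / falls all the way)

Unslowed, that rate gave 41.7% of the charge by 50 h, but I saw two slowing factors. Substrate fell to 64.5% at 48.0 h on the mean of both runs, so, taking the fall as straight and the rate as following substrate, I put the making of target on average at 0.823 of its starting rate. Then I followed one reacted molecule of substrate and asked its chance of still being target, which I called the keep, the running selectivity for target: 0.648 at 48.0 h, less than the 0.952 at 12.0 h. Together the factors left 0.533 of the unslowed gain, or 22.2% of the charge, so I committed to 0.0666 M, 0.133 M, 0.266 M and 0.555 M, a row that rises all the way, holding teal loosest, since its figure lay above the 0.432 M that the eta run reached.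

The forecast stood slightly above my row at teal, with 0.07 M, 0.14 M, 0.28 M and 0.59 M, a row that rises all the way, and said: “I therefore expect proportionality, with a wider range for teal”.

The flasks gave 0.0703 M, 0.140 M, 0.279 M and 0.430 M, a row that rises all the way.

    2 dissolved gas → homo dimer (k = 0.0120 /M/min)
    crystals ⇌ target, rate k2*(cs2 - [target]) while solid is left; crystals form when [target] > cs2 (solubility = 0.420 M, k = 0.0120 /min)
    dissolved gas + target → over-reacted product (k = 0.00180 /M/min)
    gas phase ⇌ dissolved gas, rate k4*(csat - [dissolved gas]) (kL = 0.0260 /min)
    substrate + dissolved gas → target (k = 9.10 × 10⁻⁴ /M/min)

In the ochre flask 63.0% of the substrate remained at the end, so the keep applied to the 37.0% reacted gave 0.0719 M against the 0.0703 M found. In the teal flask the same keep, which counts target in all its forms, applied to 35.3% reacted gave 0.572 M, more than the 0.430 M free there, and crystals form above 0.42 M. Of the teal charge, 24.1% stood as target at 50.0 h, crystals counted in, and 6.94% of the charge was in crystals.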